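**Plan**

- Cuts, in retrosynthetic order: the three O–benzyl bonds; the C3–C4 bond of ring C (pyranone of the flavanone), giving the achiral formyl enol ether 11; the C2=C3 unsaturation and the O1–C2 ether bond, giving phenol 9 (ring A) and bromohydrin 7; the aryl–vinyl bond, giving bromide 5; ring D (dimethylpyranone fused to ring B), giving acetophenone 3 and acetone.
- Enabling feature: ring C is a β-aryloxy ketone. Its C4 carbonyl lies between the unsubstituted C3 methylene and C4a (ortho to O1), and C2 carries one H. The array O1–C2(H)(Ar)–C3H2–C4(=O) is therefore the formal adduct of a ring-A formyl C–H across an O1–C2(Ar)=C3H2 enol ether.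
- Forward order: ring D by Kabbe condensation on the brominated ring-B acetophenone; two-carbon unit by Suzuki vinylation and bromohydrin formation; union with ring A through O1 (Mitsunobu); C2=C3 by dehydrobromination; ring C by enantioselective intramolecular hydroacylation; global debenzylation.
- Stereochemistry: C2 is the only stereocentre. It is set in the ring-C closure by the chiral rhodium bisphosphine catalyst during hydride delivery to C2. The racemic centre carried in 7 and 10 is erased in step 8.

Key step: step 9

Assumption: the sense of induction of a given ligand antipode cannot be derived with certainty for this new substrate class; the MeO-BIPHEP enantiomer that gives the (2S) series is to be chosen by a small-scale trial.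

**Step 1**
Reactants: 1 2',3'-dihydroxyacetophenone
Product: 2 1-[3-(benzyloxy)-2-hydroxyphenyl]ethan-1-one
Conditions: NaH (2.1 equiv), DMSO, rt; BnBr (1.0 equiv), rt; aq. HCl work-up
Reagents that add atoms: benzyl bromide BrCc1ccccc1
Why: Williamson etherification of the catecholate dianion, in which the 3-oxide (neither conjugated with nor chelated to the acetyl group) is the more nucleophilic oxygen and should take up the single equivalent of BnBr.

**Step 2**
Reactants: 2 1-[3-(benzyloxy)-2-hydroxyphenyl]ethan-1-one
Product: 3 1-[3-(benzyloxy)-5-bromo-2-hydroxyphenyl]ethan-1-one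
Conditions: NBS (1.05 equiv), MeCN, 0 °C to rt
Reagents that add atoms: N-bromosuccinimide O=C1CCC(=O)N1Br
Why: Electrophilic aromatic bromination para to the free phenol (C5), the position activated by the hydroxyl group and meta to the acetyl group, as in the bromination of related 2-hydroxy-3-alkoxy aryl carbonyl compounds.

**Step 3**
Reactants: 3 1-[3-(benzyloxy)-5-bromo-2-hydroxyphenyl]ethan-1-one
Product: 5 8-(benzyloxy)-6-bromo-2,2-dimethylchroman-4-one, via enone 4 (not isolated)
Conditions: acetone (5 equiv), pyrrolidine (1.0 equiv), MeOH, 50 °C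
Reagents that add atoms: acetone CC(C)=O
Why: Kabbe condensation, in which amine-mediated aldol condensation of the methyl ketone with acetone gives the o-hydroxyaryl enone 4, and oxa-Michael addition of the phenol then closes ring D.

**Step 4**
Reactants: 5 8-(benzyloxy)-6-bromo-2,2-dimethylchroman-4-one
Product: 6 8-(benzyloxy)-6-ethenyl-2,2-dimethylchroman-4-one
Conditions: vinylboronic acid pinacol ester (1.3 equiv), Pd(dppf)Cl2 (3 mol %), K2CO3 (2.5 equiv), 1,4-dioxane/H2O 4:1, 85 °C
Reagents that add atoms: 4,4,5,5-tetramethyl-2-vinyl-1,3,2-dioxaborolane C=CB1OC(C)(C)C(C)(C)O1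
Why: Suzuki–Miyaura coupling of an unhindered aryl bromide (oxidative addition to zerovalent palladium, transmetalation, reductive elimination); the ketone and the benzyl ether are inert to these conditions.

**Step 5**
Reactants: 6 8-(benzyloxy)-6-ethenyl-2,2-dimethylchroman-4-one
Product: 7 8-(benzyloxy)-6-(2-bromo-1-hydroxyethyl)-2,2-dimethylchroman-4-one (racemic)
Conditions: NBS (1.1 equiv), THF/H2O 3:1, 0 °C to rt
Reagents that add atoms: N-bromosuccinimide O=C1CCC(=O)N1Br; water O
Why: Bromohydrin formation, in which the bromonium ion of the p-alkoxystyrene is opened by water at the benzylic carbon (Markovnikov); the new stereocentre is racemic and is removed in step 8.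

**Step 6**
Reactants: 8 2,4,6-trihydroxybenzaldehyde
Product: 9 2,4-bis(benzyloxy)-6-hydroxybenzaldehyde
Conditions: BnBr (2.05 equiv), K2CO3 (2.1 equiv), DMF, 0 °C to rt
Reagents that add atoms: benzyl bromide BrCc1ccccc1
Why: Williamson etherification that should stop at the dibenzyl ether, because the last ortho hydroxyl group is hydrogen-bonded to the formyl group and is the least reactive.

**Step 7**
Reactants: 7 8-(benzyloxy)-6-(2-bromo-1-hydroxyethyl)-2,2-dimethylchroman-4-one; 9 2,4-bis(benzyloxy)-6-hydroxybenzaldehyde
Product: 10 2,4-bis(benzyloxy)-6-{1-[8-(benzyloxy)-2,2-dimethyl-4-oxochroman-6-yl]-2-bromoethoxy}benzaldehyde (racemic)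
Conditions: PPh3 (1.3 equiv), DIAD (1.3 equiv), THF, 0 °C to rt
Reagents that add atoms: none
Why: Mitsunobu etherification of an acidic salicylaldehyde-type phenol with a secondary benzylic alcohol forms the O1–C2 bond; the configuration at this carbon is irrelevant because it becomes trigonal in step 8.

**Step 8**
Reactants: 10 2,4-bis(benzyloxy)-6-{1-[8-(benzyloxy)-2,2-dimethyl-4-oxochroman-6-yl]-2-bromoethoxy}benzaldehyde
Product: 11 2,4-bis(benzyloxy)-6-({1-[8-(benzyloxy)-2,2-dimethyl-4-oxochroman-6-yl]ethenyl}oxy)benzaldehyde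
Conditions: DBU (3 equiv), toluene, 80 °C; filtration through Et3N-deactivated silica
Reagents that add atoms: none
Why: E2 dehydrobromination of a β-bromo ether, the classical route to α-alkoxystyrenes; the only β-hydrogen is the benzylic, oxygen-bearing one, so only the 1,1-disubstituted enol ether can form, and the amidine base should spare the formyl group and the chromanone.

**Step 9**
Reactants: 11 2,4-bis(benzyloxy)-6-({1-[8-(benzyloxy)-2,2-dimethyl-4-oxochroman-6-yl]ethenyl}oxy)benzaldehyde
Product: 12 (2S)-5,7-bis(benzyloxy)-2-[8-(benzyloxy)-2,2-dimethyl-4-oxochroman-6-yl]chroman-4-one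
Conditions: [Rh(cod)2]BF4 (5 mol %), the appropriate MeO-BIPHEP enantiomer (5.5 mol %), acid-free THF, 60 °C, argon
Reagents that add atoms: none
Why: Proposed new method: a cationic bisphosphine complex of monovalent rhodium should insert into the formyl C–H bond of 11 to give an acyl hydride of trivalent rhodium; the C2=C3 enol ether bond then inserts into Rh–H with hydride going to C2 and rhodium to the C3 methylene, and C–C reductive elimination from the seven-membered acyl–alkyl rhodacycle forms the C3–C4 bond and frees the catalyst. The closest known reaction type is the enantioselective rhodium-catalysed intramolecular hydroacylation of 1,1-disubstituted alkenes (2-isopropenylbenzaldehydes to 3-substituted indanones, N-(1-arylvinyl)indole-2-carbaldehydes to 3-aryl dihydropyrroloindolones, heteroatom-tethered methallyl aldehydes to medium-ring ketones), which has not been shown for 1-arylvinyl ethers of salicylaldehydes. Ring C closes in a 6-endo-trig mode with respect to C2=C3, both alkene carbons ending up in the ring. The C2 stereocentre is created when hydride is delivered to the prochiral C2 terminus, and its configuration is controlled by the chiral bisphosphine alone, which differentiates the two faces of the coordinated alkene; the neutral conditions leave no retro-oxa-Michael path for racemisation. The step needs acyl transfer to C3 in preference to the 5-exo alternative (a 2-aryl-2-methylbenzofuran-3-one), which the 1,1-disubstitution should secure by disfavouring a tertiary alkyl rhodium species and reductive elimination to a quaternary carbon; it needs hydroacylation to outrun decarbonylation, which the two ortho oxygen substituents of the aldehyde (O1 and the 5-benzyloxy group) should help by chelating the acyl rhodium intermediate; and it needs strict exclusion of protic acid, since 11 would otherwise condense to a flavylium ion.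

**Step 10**
Reactants: 12 (2S)-5,7-bis(benzyloxy)-2-[8-(benzyloxy)-2,2-dimethyl-4-oxochroman-6-yl]chroman-4-one
Product: 13 (2S)-5,7-dihydroxy-2-(8-hydroxy-2,2-dimethyl-4-oxochroman-6-yl)chroman-4-one (target)
Conditions: H2 (1 atm), 10% Pd/C, EtOAc/MeOH 1:1, rt
Reagents that add atoms: none
Why: Hydrogenolysis of the three aryl benzyl ethers under neutral conditions, routine for benzylated flavanones, should leave the aryl ketones and the C2–O1 bond intact and cannot epimerise C2.

**Compound list**

1 | 2',3'-dihydroxyacetophenone | CC(=O)c1cccc(O)c1O | starting material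
2 | 1-[3-(benzyloxy)-2-hydroxyphenyl]ethan-1-one | CC(=O)c1cccc(OCc2ccccc2)c1O | intermediate
3 | 1-[3-(benzyloxy)-5-bromo-2-hydroxyphenyl]ethan-1-one | CC(=O)c1cc(Br)cc(OCc2ccccc2)c1O | intermediate
4 | 1-[3-(benzyloxy)-5-bromo-2-hydroxyphenyl]-3-methylbut-2-en-1-one | CC(C)=CC(=O)c1cc(Br)cc(OCc2ccccc2)c1O | intermediate (not isolated)
5 | 8-(benzyloxy)-6-bromo-2,2-dimethylchroman-4-one | CC1(C)CC(=O)c2cc(Br)cc(OCc3ccccc3)c2O1 | intermediate
6 | 8-(benzyloxy)-6-ethenyl-2,2-dimethylchroman-4-one | CC1(C)CC(=O)c2cc(C=C)cc(OCc3ccccc3)c2O1 | intermediate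
7 | 8-(benzyloxy)-6-(2-bromo-1-hydroxyethyl)-2,2-dimethylchroman-4-one (racemic) | CC1(C)CC(=O)c2cc(C(O)CBr)cc(OCc3ccccc3)c2O1 | intermediate
8 | 2,4,6-trihydroxybenzaldehyde | O=Cc1c(O)cc(O)cc1O | starting material
9 | 2,4-bis(benzyloxy)-6-hydroxybenzaldehyde | O=Cc1c(O)cc(OCc2ccccc2)cc1OCc1ccccc1 | intermediate
10 | 2,4-bis(benzyloxy)-6-{1-[8-(benzyloxy)-2,2-dimethyl-4-oxochroman-6-yl]-2-bromoethoxy}benzaldehyde (racemic) | O=Cc1c(OC(CBr)c2cc(OCc4ccccc4)c3OC(C)(C)CC(=O)c3c2)cc(OCc2ccccc2)cc1OCc1ccccc1 | intermediate
11 | 2,4-bis(benzyloxy)-6-({1-[8-(benzyloxy)-2,2-dimethyl-4-oxochroman-6-yl]ethenyl}oxy)benzaldehyde | O=Cc1c(OC(=C)c2cc(OCc4ccccc4)c3OC(C)(C)CC(=O)c3c2)cc(OCc2ccccc2)cc1OCc1ccccc1 | intermediate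
12 | (2S)-5,7-bis(benzyloxy)-2-[8-(benzyloxy)-2,2-dimethyl-4-oxochroman-6-yl]chroman-4-one | CC1(C)CC(=O)c2cc([C@@H]3CC(=O)c4c(OCc5ccccc5)cc(OCc5ccccc5)cc4O3)cc(OCc3ccccc3)c2O1 | intermediate
13 | (2S)-5,7-dihydroxy-2-(8-hydroxy-2,2-dimethyl-4-oxochroman-6-yl)chroman-4-one | CC1(C)CC(=O)c2cc([C@@H]3CC(=O)c4c(O)cc(O)cc4O3)cc(O)c2O1 | target

**Step count**

Total steps: 10. Longest linear sequence: 9 steps (1 to 13 through steps 1–5 and 7–10); the ring-A branch (step 6) joins at step 7.

**Steps most likely to fail**

Step 9 (proposed new method). The hydroacylation may lose to decarbonylation of the acyl rhodium hydride, to Markovnikov (5-exo) acyl transfer, to acid-triggered cyclocondensation of the substrate, or may show poor facial discrimination. The fallback sets out from 5 and returns at 12 by known chemistry. Palladium-catalysed borylation of 5 (Pd(OAc)2, XPhos, KOAc, B2(OH)4, EtOH, 80 °C) gives [8-(benzyloxy)-2,2-dimethyl-4-oxochroman-6-yl]boronic acid F1. Separately, purchased 1-[2,4-bis(benzyloxy)-6-hydroxyphenyl]ethan-1-one F2 is condensed with N,N-dimethylformamide dimethyl acetal to the enaminone (E)-1-[2,4-bis(benzyloxy)-6-hydroxyphenyl]-3-(dimethylamino)prop-2-en-1-one F3, which is cyclised with aqueous HCl to 5,7-bis(benzyloxy)-4H-chromen-4-one F4. Enantioselective conjugate addition of F1 to F4 (Pd(OCOCF3)2, the t-BuPyOx antipode that leads to the 2S series, NH4PF6, H2O, 1,2-dichloroethane, 60 °C) then forms the C2–aryl bond and the stereocentre under catalyst control, giving 12.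

Step 8. Enolisation of the chromanone by the base may open ring D or lead to aldol condensation with the formyl group, and the enol ether may be hydrolysed or cyclocondensed on acidic supports during isolation. The fallback sets out from 10 and returns at 11 without base-mediated elimination. Displacement of the primary bromide with benzeneselenol (Cs2CO3, DMF, 0 °C) gives 2,4-bis(benzyloxy)-6-{1-[8-(benzyloxy)-2,2-dimethyl-4-oxochroman-6-yl]-2-(phenylselanyl)ethoxy}benzaldehyde F5. Oxidation with NaIO4 (NaHCO3, THF/MeOH/H2O, 0 °C) gives the selenoxide 2,4-bis(benzyloxy)-6-{1-[8-(benzyloxy)-2,2-dimethyl-4-oxochroman-6-yl]-2-(phenylseleninyl)ethoxy}benzaldehyde F6, which should undergo thermal syn-elimination at rt to 40 °C under near-neutral conditions to 11.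

Step 7. The activated benzylic oxyphosphonium intermediate may ionise or eliminate to a bromostyrene faster than the hydrogen-bonded phenol substitutes. The fallback sets out from 6 (with 9) and returns at 10 by alkylation in place of redox condensation. Addition of Br2 to 6 (CH2Cl2, −78 °C) gives 8-(benzyloxy)-6-(1,2-dibromoethyl)-2,2-dimethylchroman-4-one F7, whose benzylic bromide, activated by the para ring oxygen, should be displaced by the phenoxide of 9 (Cs2CO3, DMF, rt) to give 10.

**Further compounds**

F1 | step 9 | [8-(benzyloxy)-2,2-dimethyl-4-oxochroman-6-yl]boronic acid | CC1(C)CC(=O)c2cc(B(O)O)cc(OCc3ccccc3)c2O1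
F2 | step 9 | 1-[2,4-bis(benzyloxy)-6-hydroxyphenyl]ethan-1-one (purchased) | CC(=O)c1c(O)cc(OCc2ccccc2)cc1OCc1ccccc1
F3 | step 9 | (E)-1-[2,4-bis(benzyloxy)-6-hydroxyphenyl]-3-(dimethylamino)prop-2-en-1-one | CN(C)/C=C/C(=O)c1c(O)cc(OCc2ccccc2)cc1OCc1ccccc1
F4 | step 9 | 5,7-bis(benzyloxy)-4H-chromen-4-one | O=c1ccoc2cc(OCc3ccccc3)cc(OCc3ccccc3)c12
F5 | step 8 | 2,4-bis(benzyloxy)-6-{1-[8-(benzyloxy)-2,2-dimethyl-4-oxochroman-6-yl]-2-(phenylselanyl)ethoxy}benzaldehyde | O=Cc1c(OC(C[Se]c5ccccc5)c2cc(OCc4ccccc4)c3OC(C)(C)CC(=O)c3c2)cc(OCc2ccccc2)cc1OCc1ccccc1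
F6 | step 8 | 2,4-bis(benzyloxy)-6-{1-[8-(benzyloxy)-2,2-dimethyl-4-oxochroman-6-yl]-2-(phenylseleninyl)ethoxy}benzaldehyde | O=Cc1c(OC(C[Se](=O)c5ccccc5)c2cc(OCc4ccccc4)c3OC(C)(C)CC(=O)c3c2)cc(OCc2ccccc2)cc1OCc1ccccc1
F7 | step 7 | 8-(benzyloxy)-6-(1,2-dibromoethyl)-2,2-dimethylchroman-4-one | CC1(C)CC(=O)c2cc(C(Br)CBr)cc(OCc3ccccc3)c2O1
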